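The plan disconnects the C3–C3a bond of the cyclopentane ring (hydroazulene numbering: C3 is the isopropyl carbinol carbon, C3a the ring-fusion CH, C4 the benzoate carbon). C3a sits α to C4, which can be a carbonyl, and C3 bears oxygen, so a rhodium carbenoid at C3a can insert into the oxygen-activated C3–H bond of a side chain. In one operation this closes the five-membered ring, creates the tetrasubstituted carbinol with retention from a secondary silyl ether set by asymmetric hydrogenation, and fixes C3a by cis fusion. The precursor is an α-diazo-γ-butyrolactone whose lactone ties the C4 carbonyl to the C8 oxygen; methallyl addition and ring-closing metathesis then build the cycloheptene.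

Key step: step 11

Remark: bicyclic compounds carry hydroazulene locants (C3 carbinol, C3a and C8a ring fusion, C4 and C8 ester carbons); the ligand antipodes in steps 1 and 6 are those expected by the accepted models to give the configurations drawn, and the other antipode is taken if the sense proves opposite.

Step 1
Reactants: 1 methyl 4-methyl-3-oxopentanoate
Product: 2 methyl (3S)-3-hydroxy-4-methylpentanoate
Conditions: H2 (50 atm), RuCl2[(R)-BINAP] (0.1 mol %), MeOH, 50 °C
Reagents that add atoms: none
Why: Noyori asymmetric hydrogenation of a β-keto ester, in which the ester-chelated ruthenium hydride should deliver hydrogen to the face that gives the (S)-carbinol, the future C3.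

Step 2
Reactants: 2 methyl (3S)-3-hydroxy-4-methylpentanoate
Product: 3 methyl (3S)-3-[(tert-butyldimethylsilyl)oxy]-4-methylpentanoate
Conditions: TBSCl, imidazole, DMF, rt
Reagents that add atoms: tert-butyldimethylsilyl chloride, CC(C)(C)[Si](C)(C)Cl
Why: Standard silylation of a secondary alcohol; the silyl ether later activates the adjacent C–H bond and blocks retro-aldol pathways until the last step.

Step 3
Reactants: 3 methyl (3S)-3-[(tert-butyldimethylsilyl)oxy]-4-methylpentanoate
Product: 4 (3S)-3-[(tert-butyldimethylsilyl)oxy]-4-methylpentan-1-ol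
Conditions: i-Bu2AlH (2.5 equiv), CH2Cl2, −78 → 0 °C; aq. potassium sodium tartrate
Reagents that add atoms: none
Why: Ester reduction to the primary alcohol with excess aluminium hydride, which leaves the stereocentre and the silyl ether untouched.

Step 4
Reactants: 4 (3S)-3-[(tert-butyldimethylsilyl)oxy]-4-methylpentan-1-ol
Product: 5 {[(3S)-1-bromo-4-methylpentan-3-yl]oxy}(tert-butyl)dimethylsilane
Conditions: CBr4, PPh3, CH2Cl2, 0 °C
Reagents that add atoms: carbon tetrabromide, BrC(Br)(Br)Br
Why: Appel bromination of the primary alcohol under neutral conditions that spare the silyl ether.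

Step 5
Reactants: 6 acrolein; 7 benzeneselenol
Product: 8 3-(phenylselanyl)propanal
Conditions: Et3N (cat.), CH2Cl2, 0 °C → rt
Reagents that add atoms: none
Why: Conjugate addition of the selenol to the enal gives a 2-(phenylselanyl)ethyl group, a masked vinyl group that cannot undergo allylic substitution or radical/carbenoid side reactions in the copper steps.

Step 6
Reactants: 8 3-(phenylselanyl)propanal; 9 methyl propiolate
Product: 10 methyl (4S)-4-hydroxy-6-(phenylselanyl)hex-2-ynoate
Conditions: Me2Zn (3 equiv), (R,R)-ProPhenol (10 mol %), Ph3PO (20 mol %), toluene, 4 °C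
Reagents that add atoms: none
Why: Zinc–ProPhenol-catalysed enantioselective alkynylation (Trost) of the aldehyde by the zinc acetylide of the propiolate, which should set the (S)-carbinol that becomes C8.

Step 7
Reactants: 10 methyl (4S)-4-hydroxy-6-(phenylselanyl)hex-2-ynoate
Product: 11 (5S)-4-methyl-5-[2-(phenylselanyl)ethyl]furan-2(5H)-one
Conditions: MeMgBr (2.5 equiv), CuBr·SMe2 (20 mol %), THF, −78 °C; aq. NH4Cl; TsOH (cat.), CH2Cl2, rt
Reagents that add atoms: methylmagnesium bromide, C[Mg]Br
Why: Copper-catalysed syn-carbometalation of the ynoate places methyl on the β-carbon and leaves ester and carbinol cis, so the (Z)-4-hydroxy enoate should lactonise to the butenolide without touching the carbinol centre.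

Step 8
Reactants: 5 {[(3S)-1-bromo-4-methylpentan-3-yl]oxy}(tert-butyl)dimethylsilane; 11 (5S)-4-methyl-5-[2-(phenylselanyl)ethyl]furan-2(5H)-one
Product: 14 (4R,5S)-4-{(3S)-3-[(tert-butyldimethylsilyl)oxy]-4-methylpentyl}-4-methyl-5-[2-(phenylselanyl)ethyl]oxolan-2-one, via Grignard reagent 12 (not isolated), via silyl ketene acetal 13 (not isolated)
Conditions: 5, Mg, THF, rt; then CuBr·SMe2 (20 mol %), Me3SiCl, 11, THF, −78 → −30 °C; aq. NH4Cl
Reagents that add atoms: none
Why: Chlorotrimethylsilane-accelerated copper-catalysed conjugate addition to a 4-methylbutenolide, which should occur anti to the C5 substituent and so set the quaternary centre (future C8a) with methyl cis to the selenoethyl group; the silyl ketene acetal is hydrolysed on work-up.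

Step 9
Reactants: 14 (4R,5S)-4-{(3S)-3-[(tert-butyldimethylsilyl)oxy]-4-methylpentyl}-4-methyl-5-[2-(phenylselanyl)ethyl]oxolan-2-one
Product: 16 (4R,5S)-4-{(3S)-3-[(tert-butyldimethylsilyl)oxy]-4-methylpentyl}-5-ethenyl-4-methyloxolan-2-one, via selenoxide 15 (not isolated)
Conditions: 30% H2O2, pyridine, CH2Cl2, 0 °C → rt
Reagents that add atoms: none
Why: Selenoxide syn-elimination at room temperature unmasks the vinyl group; only the CH2 next to C5 carries β-hydrogens, so a single alkene can form.

Step 10
Reactants: 16 (4R,5S)-4-{(3S)-3-[(tert-butyldimethylsilyl)oxy]-4-methylpentyl}-5-ethenyl-4-methyloxolan-2-one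
Product: 18 (4R,5S)-4-{(3S)-3-[(tert-butyldimethylsilyl)oxy]-4-methylpentyl}-3-diazo-5-ethenyl-4-methyloxolan-2-one, via trifluoroacetyl lactone 17 (not isolated)
Conditions: LiN(SiMe3)2, THF, −78 °C; CF3CO2CH2CF3; then MsN3, Et3N, H2O, MeCN, rt
Reagents that add atoms: methanesulfonyl azide, CS(=O)(=O)N=[N+]=[N-]
Why: Detrifluoroacetylative diazo transfer (Danheiser); the lactone has one enolisable position, so the diazo group can only enter at C3 of the oxolanone.

Step 11
Reactants: 18 (4R,5S)-4-{(3S)-3-[(tert-butyldimethylsilyl)oxy]-4-methylpentyl}-3-diazo-5-ethenyl-4-methyloxolan-2-one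
Product: 19 (3S,3aR,6S,6aR)-6-[(tert-butyldimethylsilyl)oxy]-3-ethenyl-3a-methyl-6-(propan-2-yl)hexahydro-1H-cyclopenta[c]furan-1-one
Conditions: Rh2(OAc)4 (1 mol %), CH2Cl2, 40 °C, slow addition of 18
Reagents that add atoms: none
Why: Rh2(OAc)4 expels dinitrogen from 18 to give an electrophilic rhodium carbenoid at the lactone α-carbon, which inserts into the tertiary, oxygen-activated C–H bond five atoms away through a three-centre, hydride-transfer-like transition state. The closest known reaction type is the rhodium-mediated 1,5 C–H insertion of α-diazo carbonyl compounds used for cyclopentane construction (Taber), including insertion next to ether oxygen. The cyclopentane closes in the 1,5-insertion mode and can only be cis-fused to the lactone, which fixes C6a (C3a of the target). Insertion proceeds with retention, so the tetrasubstituted carbinol C6 (C3 of the target) takes its configuration from the secondary silyl ether of step 1, the new ring bond replacing hydrogen. The step needs 1,5-insertion to win over 1,2-shift, 1,6-insertion into the isopropyl methine, ylide formation and cyclopropanation; the quaternary neighbour of the carbenoid has no hydrogen, the silyloxy group activates only the target methine and is a poor ylide donor, and the vinyl group cannot reach the carbenoid.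

Step 12
Reactants: 19 (3S,3aR,6S,6aR)-6-[(tert-butyldimethylsilyl)oxy]-3-ethenyl-3a-methyl-6-(propan-2-yl)hexahydro-1H-cyclopenta[c]furan-1-one; 20 2-methylallylmagnesium chloride
Product: 21 (3S,3aR,6S,6aR)-6-[(tert-butyldimethylsilyl)oxy]-3-ethenyl-3a-methyl-1-(2-methylprop-2-en-1-yl)-6-(propan-2-yl)hexahydro-1H-cyclopenta[c]furan-1-ol (lactol, both anomers)
Conditions: THF, −78 °C; aq. NH4Cl at −78 °C
Reagents that add atoms: none
Why: Addition of an allylic Grignard reagent to the hindered lactone carbonyl should stop at the magnesium hemiketalate at low temperature, as in the addition of allyl Grignard reagents to sugar lactones.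

Step 13
Reactants: 21 lactol (both anomers)
Product: 22 (3S,3aR,8S,8aR)-3-[(tert-butyldimethylsilyl)oxy]-8-hydroxy-6,8a-dimethyl-3-(propan-2-yl)-2,3,3a,5,8,8a-hexahydroazulen-4(1H)-one (in equilibrium with its oxygen-bridged hemiketal)
Conditions: second-generation Grubbs catalyst (5 mol %), CH2Cl2, 40 °C
Reagents that add atoms: none
Why: Ring-closing metathesis of the vinyl and methallyl groups, which are held cis on the oxolane ring (anomers interconvert through the open hydroxy ketone), closes the cycloheptene with the trisubstituted C6=C7 double bond and loses ethene.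

Step 14
Reactants: 22 hydroxy enone; 23 3-methylbutanoic anhydride
Product: 24 (3S,3aR,8S,8aR)-3-[(tert-butyldimethylsilyl)oxy]-6,8a-dimethyl-4-oxo-3-(propan-2-yl)-1,2,3,3a,4,5,8,8a-octahydroazulen-8-yl 3-methylbutanoate
Conditions: DMAP (cat.), pyridine, CH2Cl2, 0 °C → rt
Reagents that add atoms: none
Why: DMAP-catalysed acylation of the only acylable hydroxyl (the secondary C8 hydroxyl of the open tautomer), which places the isovalerate while C4 is still a ketone and so differentiates the two oxygens without protecting groups.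

Step 15
Reactants: 24 keto ester
Product: 25 (3S,3aS,4R,8S,8aR)-3-[(tert-butyldimethylsilyl)oxy]-4-hydroxy-6,8a-dimethyl-3-(propan-2-yl)-1,2,3,3a,4,5,8,8a-octahydroazulen-8-yl 3-methylbutanoate
Conditions: LiBH(s-Bu)3, THF, −78 °C; AcOH at −78 °C
Reagents that add atoms: none
Why: The bulky hydride should attack the convex face of the cis-fused bicycle, anti to the substituted C3 on the neighbouring ring-fusion carbon, giving the 4R alcohol (hydroxyl cis to C3 and to the C8 ester); the cold acidic quench avoids enolisation and acyl migration.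

Step 16
Reactants: 25 hydroxy ester; 26 4-[(tert-butyldimethylsilyl)oxy]benzoic acid
Product: 28 (3S,3aS,4R,8S,8aR)-3-[(tert-butyldimethylsilyl)oxy]-6,8a-dimethyl-8-[(3-methylbutanoyl)oxy]-3-(propan-2-yl)-1,2,3,3a,4,5,8,8a-octahydroazulen-4-yl 4-[(tert-butyldimethylsilyl)oxy]benzoate, via mixed anhydride 27 (not isolated)
Conditions: 26, 2,4,6-trichlorobenzoyl chloride, Et3N, THF, rt; then 25, DMAP, toluene, 60 °C
Reagents that add atoms: none
Why: Yamaguchi esterification through the mixed anhydride acylates the hindered secondary alcohol with retention at C4, while the tertiary silyl ether and the isovalerate stay intact.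

Step 17
Reactants: 28 bis-silyl diester
Product: 29 (3S,3aS,4R,8S,8aR)-3-hydroxy-6,8a-dimethyl-8-[(3-methylbutanoyl)oxy]-3-(propan-2-yl)-1,2,3,3a,4,5,8,8a-octahydroazulen-4-yl 4-hydroxybenzoate (target)
Conditions: HF·pyridine, pyridine, THF, 0 → 40 °C
Reagents that add atoms: none
Why: Fluoride cleaves the aryl and the tertiary alkyl silyl ether under weakly acidic conditions that should spare both esters; no stereocentre is touched.

Compound list
1 | methyl 4-methyl-3-oxopentanoate | COC(=O)CC(=O)C(C)C | starting material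
2 | methyl (3S)-3-hydroxy-4-methylpentanoate | COC(=O)C[C@H](O)C(C)C | intermediate
3 | methyl (3S)-3-[(tert-butyldimethylsilyl)oxy]-4-methylpentanoate | COC(=O)C[C@H](O[Si](C)(C)C(C)(C)C)C(C)C | intermediate
4 | (3S)-3-[(tert-butyldimethylsilyl)oxy]-4-methylpentan-1-ol | OCC[C@H](O[Si](C)(C)C(C)(C)C)C(C)C | intermediate
5 | {[(3S)-1-bromo-4-methylpentan-3-yl]oxy}(tert-butyl)dimethylsilane | BrCC[C@H](O[Si](C)(C)C(C)(C)C)C(C)C | intermediate
6 | acrolein | C=CC=O | starting material
7 | benzeneselenol | [SeH]c1ccccc1 | starting material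
8 | 3-(phenylselanyl)propanal | O=CCC[Se]c1ccccc1 | intermediate
9 | methyl propiolate | COC(=O)C#C | starting material
10 | methyl (4S)-4-hydroxy-6-(phenylselanyl)hex-2-ynoate | COC(=O)C#C[C@@H](O)CC[Se]c1ccccc1 | intermediate
11 | (5S)-4-methyl-5-[2-(phenylselanyl)ethyl]furan-2(5H)-one | O=C1C=C(C)[C@H](CC[Se]c2ccccc2)O1 | intermediate
12 | {(3S)-3-[(tert-butyldimethylsilyl)oxy]-4-methylpentyl}magnesium bromide (Grignard reagent from 5) | Br[Mg]CC[C@H](O[Si](C)(C)C(C)(C)C)C(C)C | intermediate
13 | trimethylsilyl ketene acetal of 14 (2-trimethylsilyloxy-4,5-dihydrofuran, same configuration as 14) | c1ccccc1[Se]CC[C@@H]2OC(O[Si](C)(C)C)=C[C@@]2(C)CC[C@H](O[Si](C)(C)C(C)(C)C)C(C)C | intermediate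
14 | (4R,5S)-4-{(3S)-3-[(tert-butyldimethylsilyl)oxy]-4-methylpentyl}-4-methyl-5-[2-(phenylselanyl)ethyl]oxolan-2-one | c1ccccc1[Se]CC[C@@H]2OC(=O)C[C@@]2(C)CC[C@H](O[Si](C)(C)C(C)(C)C)C(C)C | intermediate
15 | selenoxide of 14 | O=[Se](c1ccccc1)CC[C@@H]2OC(=O)C[C@@]2(C)CC[C@H](O[Si](C)(C)C(C)(C)C)C(C)C | intermediate
16 | (4R,5S)-4-{(3S)-3-[(tert-butyldimethylsilyl)oxy]-4-methylpentyl}-5-ethenyl-4-methyloxolan-2-one | C=C[C@@H]1OC(=O)C[C@@]1(C)CC[C@H](O[Si](C)(C)C(C)(C)C)C(C)C | intermediate
17 | 3-(trifluoroacetyl) derivative of 16 | C=C[C@@H]1OC(=O)C(C(=O)C(F)(F)F)[C@@]1(C)CC[C@H](O[Si](C)(C)C(C)(C)C)C(C)C | intermediate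
18 | (4R,5S)-4-{(3S)-3-[(tert-butyldimethylsilyl)oxy]-4-methylpentyl}-3-diazo-5-ethenyl-4-methyloxolan-2-one | C=C[C@@H]1OC(=O)C(=[N+]=[N-])[C@@]1(C)CC[C@H](O[Si](C)(C)C(C)(C)C)C(C)C | intermediate
19 | (3S,3aR,6S,6aR)-6-[(tert-butyldimethylsilyl)oxy]-3-ethenyl-3a-methyl-6-(propan-2-yl)hexahydro-1H-cyclopenta[c]furan-1-one | C=C[C@@H]1OC(=O)[C@@H]2[C@@]1(C)CC[C@]2(O[Si](C)(C)C(C)(C)C)C(C)C | intermediate
20 | 2-methylallylmagnesium chloride | CC(=C)C[Mg]Cl | starting material
21 | (3S,3aR,6S,6aR)-6-[(tert-butyldimethylsilyl)oxy]-3-ethenyl-3a-methyl-1-(2-methylprop-2-en-1-yl)-6-(propan-2-yl)hexahydro-1H-cyclopenta[c]furan-1-ol (both anomers) | C=C[C@@H]1OC(O)(CC(C)=C)[C@@H]2[C@@]1(C)CC[C@]2(O[Si](C)(C)C(C)(C)C)C(C)C | intermediate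
22 | (3S,3aR,8S,8aR)-3-[(tert-butyldimethylsilyl)oxy]-8-hydroxy-6,8a-dimethyl-3-(propan-2-yl)-2,3,3a,5,8,8a-hexahydroazulen-4(1H)-one | CC1=C[C@H](O)[C@]2(C)CC[C@](O[Si](C)(C)C(C)(C)C)(C(C)C)[C@@H]2C(=O)C1 | intermediate
23 | 3-methylbutanoic anhydride | CC(C)CC(=O)OC(=O)CC(C)C | starting material
24 | (3S,3aR,8S,8aR)-3-[(tert-butyldimethylsilyl)oxy]-6,8a-dimethyl-4-oxo-3-(propan-2-yl)-1,2,3,3a,4,5,8,8a-octahydroazulen-8-yl 3-methylbutanoate | CC1=C[C@H](OC(=O)CC(C)C)[C@]2(C)CC[C@](O[Si](C)(C)C(C)(C)C)(C(C)C)[C@@H]2C(=O)C1 | intermediate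
25 | (3S,3aS,4R,8S,8aR)-3-[(tert-butyldimethylsilyl)oxy]-4-hydroxy-6,8a-dimethyl-3-(propan-2-yl)-1,2,3,3a,4,5,8,8a-octahydroazulen-8-yl 3-methylbutanoate | CC1=C[C@H](OC(=O)CC(C)C)[C@]2(C)CC[C@](O[Si](C)(C)C(C)(C)C)(C(C)C)[C@@H]2[C@H](O)C1 | intermediate
26 | 4-[(tert-butyldimethylsilyl)oxy]benzoic acid | CC(C)(C)[Si](C)(C)Oc1ccc(cc1)C(O)=O | starting material
27 | 4-[(tert-butyldimethylsilyl)oxy]benzoic 2,4,6-trichlorobenzoic anhydride | CC(C)(C)[Si](C)(C)Oc1ccc(cc1)C(=O)OC(=O)c1c(Cl)cc(Cl)cc1Cl | intermediate
28 | (3S,3aS,4R,8S,8aR)-3-[(tert-butyldimethylsilyl)oxy]-6,8a-dimethyl-8-[(3-methylbutanoyl)oxy]-3-(propan-2-yl)-1,2,3,3a,4,5,8,8a-octahydroazulen-4-yl 4-[(tert-butyldimethylsilyl)oxy]benzoate | CC1=C[C@H](OC(=O)CC(C)C)[C@]2(C)CC[C@](O[Si](C)(C)C(C)(C)C)(C(C)C)[C@@H]2[C@H](OC(=O)c2ccc(O[Si](C)(C)C(C)(C)C)cc2)C1 | intermediate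
29 | (3S,3aS,4R,8S,8aR)-3-hydroxy-6,8a-dimethyl-8-[(3-methylbutanoyl)oxy]-3-(propan-2-yl)-1,2,3,3a,4,5,8,8a-octahydroazulen-4-yl 4-hydroxybenzoate | CC1=C[C@H](OC(=O)CC(C)C)[C@]2(C)CC[C@](O)(C(C)C)[C@@H]2[C@H](OC(=O)c2ccc(O)cc2)C1 | target

Total step count: 17. Longest linear sequence: 14 steps (steps 1–4, then 8–17).

Steps most likely to fail

Step 11. The carbenoid may be consumed by 1,6-insertion into the isopropyl methine, by a 1,2-alkyl shift or by dimerisation before it reaches the hindered methine. The fallback makes the same bond by a reductive ketyl coupling; it sets out from diazo lactone 18 and comes back at bicyclic lactone 19. Dimethyldioxirane in acetone at −78 °C turns the diazo carbon into a ketone and gives the α-keto lactone F1. HF·pyridine frees the side-chain carbinol to give the hydroxy keto lactone F2, and Dess–Martin periodinane gives the diketo lactone F3. SmI2 in THF at −78 °C then joins the two ketone carbons in a chelated pinacol cyclisation to the cis-fused cis-diol F4; its side-chain hydroxyl is cis to the hydroxyl on the lactone α-carbon and therefore trans to the lactone carbonyl, as in 19. Excess SmI2 with HMPA and t-BuOH removes the hydroxyl α to the lactone carbonyl to give the hydroxy lactone F5, and TBSOTf with 2,6-lutidine gives 19.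

Step 14. Acylation may stall on the oxygen-bridged hemiketal tautomer of 22, and the basic medium may move the β,γ double bond into conjugation. The fallback places the isovalerate before the ketone exists; it sets out from bicyclic lactone 19 and comes back at keto ester 24. MeNH(OMe)·HCl and AlMe3 in CH2Cl2 open the lactone to the hydroxy Weinreb amide F6. Anhydride 23 with DMAP gives the amide ester F7, and Grignard reagent 20 in THF at −78 °C adds once to the amide to give the dienyl keto ester F8. Ring-closing metathesis with second-generation Hoveyda–Grubbs catalyst in toluene at 80 °C then gives 24.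

Step 15. Hydride delivery to the flexible cycloheptenone may show poor facial selectivity. The fallback converges both epimers by an esterification with inversion; it sets out from keto ester 24 and comes back at diester 28. The 4S alcohol F9 formed beside 25 (or made on purpose with NaBH4 and CeCl3 in MeOH if that face proves preferred) is separated. It is esterified with acid 26 under Mitsunobu conditions (PPh3, DIAD, toluene), which inverts C4 and gives 28, while 25 itself goes on through step 16.

Further compounds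
F1 | step 11 | 3-oxo analogue of lactone 16 (α-keto lactone) | C=C[C@@H]1OC(=O)C(=O)[C@@]1(C)CC[C@H](O[Si](C)(C)C(C)(C)C)C(C)C
F2 | step 11 | desilylated F1 (side-chain secondary alcohol) | C=C[C@@H]1OC(=O)C(=O)[C@@]1(C)CC[C@H](O)C(C)C
F3 | step 11 | diketo lactone (side chain 4-methyl-3-oxopentyl) | C=C[C@@H]1OC(=O)C(=O)[C@@]1(C)CCC(=O)C(C)C
F4 | step 11 | cis-fused 6,6a-dihydroxy analogue of 19 without silyl group (cis-diol) | C=C[C@@H]1OC(=O)[C@]2(O)[C@@]1(C)CC[C@]2(O)C(C)C
F5 | step 11 | 6-hydroxy analogue of 19 (silyl group absent) | C=C[C@@H]1OC(=O)[C@@H]2[C@@]1(C)CC[C@]2(O)C(C)C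
F6 | step 14 | hydroxy Weinreb amide from 19 | C=C[C@H](O)[C@]1(C)CC[C@](O[Si](C)(C)C(C)(C)C)(C(C)C)[C@@H]1C(=O)N(C)OC
F7 | step 14 | 3-methylbutanoate of F6 | C=C[C@H](OC(=O)CC(C)C)[C@]1(C)CC[C@](O[Si](C)(C)C(C)(C)C)(C(C)C)[C@@H]1C(=O)N(C)OC
F8 | step 14 | dienyl keto ester (open-chain precursor of 24) | C=C[C@H](OC(=O)CC(C)C)[C@]1(C)CC[C@](O[Si](C)(C)C(C)(C)C)(C(C)C)[C@@H]1C(=O)CC(C)=C
F9 | step 15 | C4 epimer (4S) of alcohol 25 | CC1=C[C@H](OC(=O)CC(C)C)[C@]2(C)CC[C@](O[Si](C)(C)C(C)(C)C)(C(C)C)[C@@H]2[C@@H](O)C1
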